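The L left over at the end is the reading to start from: in cedar, oak and ash it stands flat between 0.833 d and 10.0 d, a stretch that holds the asked 8.0 d.

| setting | cedar | oak | ash | flask |
|---|---|---|---|---|
| L | 0.52 M (in portions, 3) | 0.52 M (in portions, 3) | 1 M (in portions, 3) | 0.52 M (in portions, 3) |
| X | 0.87 M | 2 M | 1.3 M | 1.30 M |
| remark | run made earlier; portions every 80 min | run made earlier; portions every 80 min | run made earlier; portions every 80 min | the portions of L follow each other after 80 min, the first at the start |
| time |  |  |  | 8.0 d |

- cedar (time / d: L / %, E / %, D / %): 0.833: 28, 15, 19; 1.67: 28, 13, 24; 2.50: 27, 16, 21; 5.00: 26, 14, 21; 10.0: 27, 14, 24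
- oak (time / d: L / %, E / %, D / %): 0.833: 8, 16, 13; 2.50: 7, 13, 14; 4.00: 9, 15, 12; 6.00: 8, 16, 12; 10.0: 6, 14, 13
- ash (time / d: L / %, E / %, D / %): 0.833: 40, 17, 20; 2.50: 38, 11, 20; 4.00: 39, 13, 20; 6.00: 38, 11, 20; 10.0: 40, 16, 19

(scatter of a reading: 1.5 percentage points)

1. how much L there is at 8.0 d, in percent of the L charged
2. how much E there is at 8.0 d, in percent of the L charged
3. how much D there is at 8.0 d, in percent of the L charged
4. how much Z there is at 8.0 d, in percent of the L charged

- the earlier runs were read with a standard deviation of 1.5 percentage points
- steps under discussion: L + X -> E; L + X -> D; X + E -> Z; X + D -> Z; 2 X -> Q; E <-> J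

Take the main step first, L + X to E or D: each L costs one X, and the flask's 1.30 M of X exceeds its 0.52 M of L, so this count sets no floor under L. Add the next step, E or D with X to Z: two X per L now cost 1.04 M, still less than the charge, so the count still sets no floor. But oak carried twice that cost, and its L stood at a mean of 7.60%, so 2 X to Q has to enter the count, and X acts as the limiting reagent despite the excess on paper. E ⇌ J takes no X itself.

At one moment L takes X in proportion to [L][X] and Q takes it in proportion to [X][X], so the X going to Q over the X going to L follows [X]/[L], a ratio that drifts as the portions of L arrive and both are consumed. A measure of the whole run is therefore needed. The depth yield w, the logarithm of L charged over L left, times L charged over X charged, serves: from a cedar mean of 27.2% it reads 0.778, and oak, with more X on the same L, gives the second reading: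

oak: w = 0.670, less than cedar's

flask, on the straight line in X between the two: w = 0.737

ln(L charged / L left) = w × X / L = 1.84, so L left = 15.9%

This reckoning, which is not the forecast's, stops at L; what remains beyond L, E and D is Z plus J, which no run reads apart. The forecast gives L 16%, E 15%, D 18% and Z 51%, with the words "Assuming J is negligible".

The flask gives L 15.1%, E 16.4%, D 17.4% and Z 43.3%, which is 7.7 percentage points below the forecast's Z.

    L + X → E (k = 0.425 /M/h)
    L + X → D (k = 0.664 /M/h)
    X + E → Z (k = 0.294 /M/h)
    X + D → Z (k = 0.928 /M/h)
    2 X → Q (k = 0.180 /M/h)
    E ⇌ J (K = 0.480, k = 0.231 /h)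

Beyond L, E and D the flask holds 51.1% of the L charged, and J accounts for 7.85% of the L charged after 8.00 d. The flask's depth yield comes to 0.756, against the 0.737 carried in. A neighbour flask, charged with 0.78 M of X, lies close to cedar's 0.87 M, so cedar's 0.778 puts its L at 31.1%, and that neighbour stands at 29.1%.

(The runs were generated by integration with made-up constants; noise was put on by code.)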